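1. The two hands' charge taken together is conserved: at any moment it stands as substrate, as product, or somewhere the readings do not show. In the flask the two substrates together, 0.800 M, are the limiting reagent, being charged below the 1.00 M of reagent.

| flask | left-handed substrate | right-handed substrate | reagent | remark | time |
|---|---|---|---|---|---|
| noon | 0.40 M | 0.40 M | 0.50 M | run made earlier |  |
| spring | 0.40 M | 0.40 M | 2 M | run made earlier |  |
| winter | 0.80 M | 0.80 M | 1 M | run made earlier |  |
| flask | 0.40 M | 0.40 M | 1.00 M |  | 8.0 d |

| run | time / d | left-handed product / % | right-handed product / % |
|---|---|---|---|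
| noon | 2.08 | 18.0 | 1.7 |
| noon | 4.00 | 21.6 | 2.6 |
| noon | 6.00 | 23.2 | 2.8 |
| noon | 8.00 | 23.4 | 3.0 |
| noon | 10.0 | 23.9 | 2.9 |
| spring | 0.833 | 31.4 | 4.9 |
| spring | 2.50 | 39.7 | 8.6 |
| spring | 4.00 | 40.4 | 10.8 |
| spring | 6.00 | 40.5 | 11.7 |
| spring | 10.0 | 41.2 | 12.1 |
| winter | 2.08 | 26.7 | 2.8 |
| winter | 4.00 | 29.7 | 4.7 |
| winter | 6.00 | 30.8 | 4.8 |
| winter | 8.00 | 30.8 | 5.0 |
| winter | 10.0 | 31.0 | 4.9 |

(each reading ± 0.3 percentage points)

* left-handed product and right-handed product together, in percent of the left-handed substrate and right-handed substrate charged together, at 8.0 d
* excess of left-handed product over right-handed product in the product at 8.0 d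
* whether the exchange between left-handed substrate and right-handed substrate keeps pace with the reaction: how far the product's excess at 8.0 d gets from its value without exchange to its value with instant exchange (above 80 % keeps pace, below 20 % hardly takes part, else lags behind)

- reagent is single-handed; left-handed substrate and right-handed substrate are mirror images of each other, charged as a racemate, each of them at the stated concentration
- an excess is the difference of the two amounts in percent of their sum
- an excess is below zero if the other one leads
- the handed part of reagent does not stay in what it makes, so the products of the two hands are mirror images too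

2. First rung, the left hand. In the spring run left-handed product reaches 31.4 % by 0.833 d, then 39.7 % at 2.50 d and 41.2 % at 10.0 d.

3. Second rung, the right hand. Spring's right-handed product still climbs, from 8.6 % at 2.50 d to 12.1 % at 10.0 d, so reagent is still at work there.

4. Yet spring's left-handed product stops 8.8 percentage points short of that hand's share. My reading is that the balance has an exit needing no reagent, and each plateau is the result of a race.

5. Take the plateau product of a hand over the rest of that hand's half of the charge, divided by the mean reagent (charge less half of what the products used). For the left hand, noon gives 2.33 L mol⁻¹, winter 2.29 L mol⁻¹ and spring 2.62 L mol⁻¹. The mean of these three is the capture number 2.41 L mol⁻¹. The same three runs give the right hand 0.163 L mol⁻¹ on average.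

6. My reckoning for the flask takes a mean reagent of 0.840 M. That gives left-handed product 33.5 % and right-handed product 6.01 %, so a yield of 39.5 % and an excess of 69.6 %. On the left hand the race stands at 2.02 to one, the exit being of like pace with the reagent step. If the exit leads over to the other hand, I expect the exchange to lag.

7. The forecast says 40 %, 69 % and hardly takes part: “So exchange hardly takes part.” On this last point my reckoning differs.

8. The flask gives 39.6 % with an excess of 67.9 %, and the exchange lags behind, getting 46 % of the way.

    reagent + left-handed substrate → left-handed product (k = 0.0342 L mol⁻¹ h⁻¹)
    reagent + right-handed substrate → right-handed product (k = 0.00298 L mol⁻¹ h⁻¹)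
    left-handed substrate ⇌ achiral form (K = 1.07, k = 0.0159 h⁻¹)
    right-handed substrate ⇌ achiral form (K = 1.07, k = 0.0159 h⁻¹)
    achiral form → waste (k = 0.0358 h⁻¹)
    achiral form → side product (k = 0.471 h⁻¹)
    reagent → decomposition product (k = 1.42 × 10⁻⁴ h⁻¹)

At 8.00 d side product holds 54.4 % of the flask's charge. The neighbour flask has 2.5 M of reagent. With spring's use of reagent its mean reagent is 2.29 M, so the capture numbers give left-handed product 42.3 % and right-handed product 13.6 %. That neighbour flask gives 42.6 % and 14.5 %.

The numbers in the tables are calculated with made-up constants.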